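**Plan**

1. Cuts: first the aryl ester C–O bond and the isopropyl–C3 bond (azulene locants of the target are used for every intermediate). Then, in one operation, C3a–C4 and C5=C6: the C4–C5 unit is an ynol ether inserted into the C3a–C6 bond of a diquinane enone.
2. Enabling feature: in the seven-membered ring the C4 oxygen is 1,3 to the C3 oxygen through C3a, and the C5=C6 alkene ends at the methyl-bearing C6. At the ketone level this is the push–pull dienone O=C3–C3a=C4(OSi)–C5=C6, the ring-opened form of a donor–acceptor cyclobutene.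
3. Forward order: five-membered ring A first (C8a quaternary centre by conjugate addition), cyclopentene ring B by aldol condensation, then enlargement of ring B by two carbons to the seven-membered ring. The isopropyl carbinol, the C4 carbinol and the ester follow.
4. Stereochemistry: C8a from a ligand-controlled copper-catalysed conjugate addition. C3 and C3a are set in an aldol-type ketol (addition anti to the 8a-methyl group, thermodynamic control available for both). C4 is set by hydride delivery from the C3 hydroxyl.

Key step: step 5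

**Route**

Step 1
Reactants: 1 3-ethoxycyclopent-2-en-1-one; 2 2-(2-bromoethyl)-2-methyl-1,3-dioxolane
Product: 5 3-[2-(2-methyl-1,3-dioxolan-2-yl)ethyl]cyclopent-2-en-1-one, via Grignard reagent 3 (not isolated), via bromomagnesium alkoxide 4 (not isolated)
Conditions: Mg, THF, 25 °C; add 1, 0 °C; then 1 M HCl, 0 °C
Reagents that add atoms: water O
Why: 1,2-Addition of the Grignard reagent to the vinylogous ester carbonyl, then acid-induced loss of ethanol with allylic transposition (Stork–Danheiser transposition), should give the 3-substituted cyclopentenone, the dioxolane surviving brief cold dilute acid; no stereocentre is formed.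

Step 2
Reactants: 5 3-[2-(2-methyl-1,3-dioxolan-2-yl)ethyl]cyclopent-2-en-1-one
Product: 6 (3R)-3-methyl-3-[2-(2-methyl-1,3-dioxolan-2-yl)ethyl]cyclopentan-1-one
Conditions: Me3Al, Cu(OTf)2 (5 mol%), chiral binaphthol-derived phosphoramidite ligand (10 mol%), Et2O, −30 °C; aq. potassium sodium tartrate
Reagents that add atoms: trimethylaluminium C[Al](C)C
Why: Copper-catalysed asymmetric conjugate addition of a methyl group to a 3-alkylcyclopentenone is an established way to all-carbon quaternary centres; the ligand selects the enone face and so sets C8a (the ligand enantiomer that gives the 3R ketone is used).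

Step 3
Reactants: 6 (3R)-3-methyl-3-[2-(2-methyl-1,3-dioxolan-2-yl)ethyl]cyclopentan-1-one
Product: 8 (3aS)-3a,6-dimethyl-3,3a,4,5-tetrahydropentalen-1(2H)-one, via diketone 7 (not isolated)
Conditions: 2 M HCl, THF, 25 °C; then KOH, MeOH, 60 °C
Reagents that add atoms: none
Why: Ketal hydrolysis then intramolecular aldol condensation of the 1,6-diketone: only the aldol from the ring α-carbon next to the quaternary centre onto the side-chain ketone (5-exo) can dehydrate, the other aldols are bridged and revert, so the fused 2-methylcyclopentenyl ketone should result with C8a unchanged.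

Step 4
Reactants: 9 acetylene
Product: 12 (ethynyloxy)tri(propan-2-yl)silane, via lithium acetylide 10 (not isolated), via lithium ethynolate 11 (not isolated)
Conditions: n-BuLi, THF, −78 °C; t-BuOOLi (from t-BuOOH and LiN(SiMe3)2), −78 to 0 °C; i-Pr3SiOTf, −78 °C
Reagents that add atoms: tert-butyl hydroperoxide CC(C)(C)OO; triisopropylsilyl trifluoromethanesulfonate CC(C)[Si](C(C)C)(C(C)C)OS(=O)(=O)C(F)(F)F
Why: Electrophilic oxygen transfer from the lithium peroxide to the acetylide gives the ynolate, which a bulky silyl triflate should silylate on oxygen and not on carbon (ynolate oxidation and O-silylation as used for substituted siloxyalkynes); no stereocentre.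

Step 5
Reactants: 8 (3aS)-3a,6-dimethyl-3,3a,4,5-tetrahydropentalen-1(2H)-one; 12 (ethynyloxy)tri(propan-2-yl)silane
Product: 14 (8aS)-6,8a-dimethyl-4-[(triisopropylsilyl)oxy]-1,7,8,8a-tetrahydroazulen-3(2H)-one, via siloxycyclobutene 13 (not isolated)
Conditions: AgNTf2 (5 mol%), CH2Cl2, −20 to 40 °C
Reagents that add atoms: none
Why: Proposed new method: the ynol ether is nucleophilic at its unsubstituted carbon (future C5), which should add in a conjugate sense to C6 of the AgNTf2-activated enone, and the resulting enolate carbon C3a should then close onto the ketenium carbon C4 (4-exo-dig) to give the donor–acceptor cyclobutene 13, a stepwise [2+2] cycloaddition of the Ficini type that is known for substituted siloxyalkynes and ynamines with simple cyclic enones but not for a terminal ynol ether and a tetrasubstituted bicyclic enone. In 13 the C3a–C6 bond carries the acceptor carbonyl C3 at one end and, through the C4=C5 double bond, the donor oxygen at the other, and it joins three contiguous quaternary carbons, so it should break in a push–pull 4π ring opening (tertiary allyl cation at C6, enolate at C3a) whose closest precedents are the two-carbon ring expansion of cyclic enamines with acetylenic esters and the thermal opening of cyclobutenes. The seven-membered ring is therefore not closed by cyclisation but arises when the bond common to the four- and five-membered rings opens, which puts the C5=C6 double bond and the C3a–C4 bond in place in one operation. No stereocentre is set: the two centres made in 13 (cis fusion on the face of the 8a-methyl group is the only strain-free mode) become trigonal again and C8a is not touched. The step needs conjugate instead of carbonyl addition of the ynol ether and attachment of the oxygenated carbon to C3a; the second is fixed by polarity, the first is favoured by activation with a soft silver salt and by the reversibility of the unproductive zwitterion closures, the conjugated strain-free dienone being the thermodynamic sink.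

Step 6
Reactants: 14 (8aS)-6,8a-dimethyl-4-[(triisopropylsilyl)oxy]-1,7,8,8a-tetrahydroazulen-3(2H)-one
Product: 16 (3R,3aR,8aS)-3-hydroxy-6,8a-dimethyl-3-(propan-2-yl)-2,3,3a,7,8,8a-hexahydroazulen-4(1H)-one, via silyl dienol ether carbinol 15 (not isolated)
Conditions: i-PrLi, CeCl3, THF, −78 °C; then AcOH, Bu4NF, THF, −78 to 0 °C
Reagents that add atoms: isopropyllithium CC(C)[Li]
Why: Carbonyl addition of the organocerium reagent to the vinylogous ester (first half of a Stork–Danheiser sequence) then buffered fluoride cleavage of the silyl enol ether should give the ketol: attack at C3 is expected anti to the 8a-methyl group and C3a is protonated last, and because the C3 hydroxyl is β to the C4 ketone both centres can equilibrate (retro-aldol/aldol, enolisation) toward the isomer drawn, the only one with the isopropyl group trans to both the 8a-methyl group and the C3a–C4 bond and with the hydroxyl able to hydrogen-bond to the ketone.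

Step 7
Reactants: 16 (3R,3aR,8aS)-3-hydroxy-6,8a-dimethyl-3-(propan-2-yl)-2,3,3a,7,8,8a-hexahydroazulen-4(1H)-one
Product: 17 (3R,3aS,4S,8aS)-6,8a-dimethyl-3-(propan-2-yl)-1,2,3,3a,4,7,8,8a-octahydroazulene-3,4-diol
Conditions: Me4NBH(OAc)3, AcOH–MeCN, −20 °C
Reagents that add atoms: none
Why: Evans–Saksena reduction: the C3 hydroxyl exchanges onto boron and hydride is delivered internally to the face of the C4 carbonyl on which C3 lies, which should give the 4S alcohol and leave the conjugated C5=C6 bond untouched.

Step 8
Reactants: 17 (3R,3aS,4S,8aS)-6,8a-dimethyl-3-(propan-2-yl)-1,2,3,3a,4,7,8,8a-octahydroazulene-3,4-diol; 18 4-(acetyloxy)benzoyl chloride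
Product: 19 (3R,3aS,4S,8aS)-3-hydroxy-6,8a-dimethyl-3-(propan-2-yl)-1,2,3,3a,4,7,8,8a-octahydroazulen-4-yl 4-(acetyloxy)benzoate
Conditions: pyridine, DMAP (cat.), CH2Cl2, 0 to 25 °C
Reagents that add atoms: none
Why: DMAP-catalysed acylation should occur only at the secondary allylic C4 hydroxyl because the tertiary C3 hydroxyl is too hindered; C4 keeps its configuration since its C–O bond is not broken.

Step 9
Reactants: 19 (3R,3aS,4S,8aS)-3-hydroxy-6,8a-dimethyl-3-(propan-2-yl)-1,2,3,3a,4,7,8,8a-octahydroazulen-4-yl 4-(acetyloxy)benzoate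
Product: 20 (3R,3aS,4S,8aS)-3-hydroxy-6,8a-dimethyl-3-(propan-2-yl)-1,2,3,3a,4,7,8,8a-octahydroazulen-4-yl 4-hydroxybenzoate
Conditions: pyrrolidine, CH2Cl2, 0 °C
Reagents that add atoms: none
Why: Aminolysis of the aryl acetate is much faster than that of the hindered secondary benzoate (chemoselective deacetylation), so only the phenol should be set free.

**Compound list**

1 | 3-ethoxycyclopent-2-en-1-one | CCOC1=CC(=O)CC1 | starting material
2 | 2-(2-bromoethyl)-2-methyl-1,3-dioxolane | CC1(CCBr)OCCO1 | starting material
3 | [2-(2-methyl-1,3-dioxolan-2-yl)ethyl]magnesium bromide | CC1(CC[Mg]Br)OCCO1 | intermediate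
4 | bromomagnesium 3-ethoxy-1-[2-(2-methyl-1,3-dioxolan-2-yl)ethyl]cyclopent-2-en-1-olate (racemic) | CCOC1=CC(CCC2(C)OCCO2)(O[Mg]Br)CC1 | intermediate
5 | 3-[2-(2-methyl-1,3-dioxolan-2-yl)ethyl]cyclopent-2-en-1-one | O=C1C=C(CCC2(C)OCCO2)CC1 | intermediate
6 | (3R)-3-methyl-3-[2-(2-methyl-1,3-dioxolan-2-yl)ethyl]cyclopentan-1-one | O=C1C[C@@](C)(CCC2(C)OCCO2)CC1 | intermediate
7 | (3S)-3-methyl-3-(3-oxobutyl)cyclopentan-1-one | O=C1C[C@@](C)(CCC(C)=O)CC1 | intermediate
8 | (3aS)-3a,6-dimethyl-3,3a,4,5-tetrahydropentalen-1(2H)-one (diquinane enone; target locants: C3 ketone, C3a=C6 double bond) | CC1=C2[C@@](C)(CC1)CCC2=O | intermediate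
9 | acetylene | C#C | starting material
10 | lithium acetylide | [Li]C#C | intermediate
11 | lithium ethynolate | [Li]OC#C | intermediate
12 | (ethynyloxy)tri(propan-2-yl)silane | C#CO[Si](C(C)C)(C(C)C)C(C)C | intermediate
13 | 4,7-dimethyl-2-[(triisopropylsilyl)oxy]tricyclo[5.3.0.0(1,4)]dec-2-en-10-one, cyclobutene cis-fused on the face of the 7-methyl group | C[C@@]12CC[C@@]3(C)CCC(=O)[C@@]13C(O[Si](C(C)C)(C(C)C)C(C)C)=C2 | intermediate
14 | (8aS)-6,8a-dimethyl-4-[(triisopropylsilyl)oxy]-1,7,8,8a-tetrahydroazulen-3(2H)-one | CC1=CC(O[Si](C(C)C)(C(C)C)C(C)C)=C2[C@@](C)(CC1)CCC2=O | intermediate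
15 | (3R,8aS)-6,8a-dimethyl-3-(propan-2-yl)-4-[(triisopropylsilyl)oxy]-1,2,3,7,8,8a-hexahydroazulen-3-ol | CC1=CC(O[Si](C(C)C)(C(C)C)C(C)C)=C2[C@@](C)(CC1)CC[C@@]2(O)C(C)C | intermediate
16 | (3R,3aR,8aS)-3-hydroxy-6,8a-dimethyl-3-(propan-2-yl)-2,3,3a,7,8,8a-hexahydroazulen-4(1H)-one | CC1=CC(=O)[C@@H]2[C@@](C)(CC1)CC[C@@]2(O)C(C)C | intermediate
17 | (3R,3aS,4S,8aS)-6,8a-dimethyl-3-(propan-2-yl)-1,2,3,3a,4,7,8,8a-octahydroazulene-3,4-diol | CC1=C[C@H](O)[C@@H]2[C@@](C)(CC1)CC[C@@]2(O)C(C)C | intermediate
18 | 4-(acetyloxy)benzoyl chloride | CC(=O)Oc1ccc(cc1)C(Cl)=O | starting material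
19 | (3R,3aS,4S,8aS)-3-hydroxy-6,8a-dimethyl-3-(propan-2-yl)-1,2,3,3a,4,7,8,8a-octahydroazulen-4-yl 4-(acetyloxy)benzoate | CC1=C[C@H](OC(=O)c2ccc(OC(C)=O)cc2)[C@@H]2[C@@](C)(CC1)CC[C@@]2(O)C(C)C | intermediate
20 | (3R,3aS,4S,8aS)-3-hydroxy-6,8a-dimethyl-3-(propan-2-yl)-1,2,3,3a,4,7,8,8a-octahydroazulen-4-yl 4-hydroxybenzoate | CC1=C[C@H](OC(=O)c2ccc(O)cc2)[C@@H]2[C@@](C)(CC1)CC[C@@]2(O)C(C)C | target

**Step count and risks**

Total step count: 9. Longest linear sequence: 8 (steps 1, 2, 3, 5, 6, 7, 8, 9); step 4 is a one-step side branch.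

Steps most likely to fail:

Step 5. The ynol ether may attack the carbonyl carbon instead of the hindered C6 (then oxetene opening to a dienoate). The zwitterion may close on oxygen to a pyran that does not go on. The cyclobutene may resist opening. The fallback uses known reactions only and closes the seven-membered ring by olefin metathesis; it sets out from 1 and returns at 17, so steps 5 to 7 are bypassed. Compound 1 and 3-methylbut-3-en-1-ylmagnesium bromide give, after cold dilute acid (Stork–Danheiser transposition), 3-(3-methylbut-3-en-1-yl)cyclopent-2-en-1-one F1. Copper-catalysed conjugate addition of Me3Al as in step 2 and trapping of the metal enolate with acrolein should give the anti aldol (2S,3S)-2-[(1S)-1-hydroxyprop-2-en-1-yl]-3-methyl-3-(3-methylbut-3-en-1-yl)cyclopentan-1-one F2 (approach of the aldehyde anti to the longer chain at the quaternary carbon, Zimmerman–Traxler anti relationship from the cyclic enolate). Et3SiCl/imidazole gives (2S,3S)-3-methyl-3-(3-methylbut-3-en-1-yl)-2-{(1S)-1-[(triethylsilyl)oxy]prop-2-en-1-yl}cyclopentan-1-one F3. Ring-closing metathesis with the second-generation Grubbs catalyst closes the trisubstituted C5=C6 alkene to (3aS,4S,8aS)-6,8a-dimethyl-4-[(triethylsilyl)oxy]-1,3a,4,7,8,8a-hexahydroazulen-3(2H)-one F4. i-PrLi/CeCl3 should add anti to the C3a substituent to give (3R,3aS,4S,8aS)-6,8a-dimethyl-3-(propan-2-yl)-4-[(triethylsilyl)oxy]-1,2,3,3a,4,7,8,8a-octahydroazulen-3-ol F5. Bu4NF then returns diol 17.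

Step 6. The secondary alkyl reagent may enolise or reduce the hindered, deactivated carbonyl instead of adding. Attack may occur from the wrong face. The adduct may lose water (elimination to the cross-conjugated dienone) or undergo retro-aldol cleavage during unmasking. The fallback builds the isopropyl group in two stages from a smaller sp2 nucleophile that cannot transfer hydride; it sets out from 14 and returns at 16. 2-Propenylmagnesium bromide/CeCl3 adds to 14 to give (3R,8aS)-6,8a-dimethyl-3-(prop-1-en-2-yl)-4-[(triisopropylsilyl)oxy]-1,2,3,7,8,8a-hexahydroazulen-3-ol F6. Buffered Bu4NF gives (3S,3aR,8aS)-3-hydroxy-6,8a-dimethyl-3-(prop-1-en-2-yl)-2,3,3a,7,8,8a-hexahydroazulen-4(1H)-one F7. Hydrogenation of the 1,1-disubstituted alkene with RhCl(PPh3)3 and H2, which should leave the trisubstituted enone alkene alone, returns 16. This fallback addresses only the addition; the elimination risk remains and is handled by the buffered unmasking.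

Step 4. The unsubstituted ynolate may oligomerise or be silylated on carbon, and the volatile product may be lost on isolation. The fallback uses commercial ethoxyacetylene as the two-carbon unit and puts the silyl group on afterwards; it sets out from 8 and returns at 14. It still relies on the reaction type of step 5. Ring expansion of 8 with ethoxyacetylene under the conditions of step 5 should give (8aS)-4-ethoxy-6,8a-dimethyl-1,7,8,8a-tetrahydroazulen-3(2H)-one F8. Aqueous HCl hydrolyses the vinylogous ester to the β-diketone (8aS)-6,8a-dimethyl-1,2,3a,7,8,8a-hexahydroazulene-3,4-dione F9 (expected to be largely enolised, C3a not fixed). i-Pr3SiOTf/Et3N should silylate the exocyclic enol oxygen at C4, the favoured enol of a 2-acylcyclopentanone, and return 14.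

Further compounds
F1 | step 5 | 3-(3-methylbut-3-en-1-yl)cyclopent-2-en-1-one | O=C1C=C(CCC(C)=C)CC1
F2 | step 5 | (2S,3S)-2-[(1S)-1-hydroxyprop-2-en-1-yl]-3-methyl-3-(3-methylbut-3-en-1-yl)cyclopentan-1-one | C=C[C@H](O)[C@@H]1[C@@](C)(CCC(C)=C)CCC1=O
F3 | step 5 | (2S,3S)-3-methyl-3-(3-methylbut-3-en-1-yl)-2-{(1S)-1-[(triethylsilyl)oxy]prop-2-en-1-yl}cyclopentan-1-one | C=C[C@H](O[Si](CC)(CC)CC)[C@@H]1[C@@](C)(CCC(C)=C)CCC1=O
F4 | step 5 | (3aS,4S,8aS)-6,8a-dimethyl-4-[(triethylsilyl)oxy]-1,3a,4,7,8,8a-hexahydroazulen-3(2H)-one | CC1=C[C@H](O[Si](CC)(CC)CC)[C@@H]2[C@@](C)(CC1)CCC2=O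
F5 | step 5 | (3R,3aS,4S,8aS)-6,8a-dimethyl-3-(propan-2-yl)-4-[(triethylsilyl)oxy]-1,2,3,3a,4,7,8,8a-octahydroazulen-3-ol | CC1=C[C@H](O[Si](CC)(CC)CC)[C@@H]2[C@@](C)(CC1)CC[C@@]2(O)C(C)C
F6 | step 6 | (3R,8aS)-6,8a-dimethyl-3-(prop-1-en-2-yl)-4-[(triisopropylsilyl)oxy]-1,2,3,7,8,8a-hexahydroazulen-3-ol | CC1=CC(O[Si](C(C)C)(C(C)C)C(C)C)=C2[C@@](C)(CC1)CC[C@@]2(O)C(C)=C
F7 | step 6 | (3S,3aR,8aS)-3-hydroxy-6,8a-dimethyl-3-(prop-1-en-2-yl)-2,3,3a,7,8,8a-hexahydroazulen-4(1H)-one | CC1=CC(=O)[C@@H]2[C@@](C)(CC1)CC[C@@]2(O)C(C)=C
F8 | step 4 | (8aS)-4-ethoxy-6,8a-dimethyl-1,7,8,8a-tetrahydroazulen-3(2H)-one | CC1=CC(OCC)=C2[C@@](C)(CC1)CCC2=O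
F9 | step 4 | (8aS)-6,8a-dimethyl-1,2,3a,7,8,8a-hexahydroazulene-3,4-dione | CC1=CC(=O)C2[C@@](C)(CC1)CCC2=O
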